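A small charge of free enzyme, 10 µM against 20 mM of starting material and 20.0 mM of second substrate, has to serve both substrates, so I work with the fraction of each charge left and not with the fraction made.

all flasks: starting material 20 mM; second substrate 20.0 mM; free enzyme 10 µM; time 10 h
- summer: temperature 20 °C
- noon: temperature −20 °C
- spring: temperature −40 °C
- dusk: temperature 0 °C

    starting material + free enzyme → spent catalyst (k1 = 1.7 M⁻¹ h⁻¹, Ea1 = 77.0 kJ mol⁻¹)
    complex A → free enzyme + target (k2 = 1300 h⁻¹, Ea2 = 84.0 kJ mol⁻¹)
    free enzyme → unfolded enzyme (k3 = 0.0018 h⁻¹, Ea3 = 204 kJ mol⁻¹)
    starting material + free enzyme ⇌ complex A (K4 = 580 M⁻¹, k4 = 64000 M⁻¹ h⁻¹, Ea4 = 36.0 kJ mol⁻¹, ΔH4 = −31.0 kJ mol⁻¹)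
    second substrate + free enzyme ⇌ complex B (K5 = 130 M⁻¹, k5 = 8.0 × 10⁵ M⁻¹ h⁻¹, Ea5 = 44.0 kJ mol⁻¹, ΔH5 = −23.0 kJ mol⁻¹)
    complex B → free enzyme + second product (k6 = 400 h⁻¹, Ea6 = 79.0 kJ mol⁻¹)
    (constants at 20 °C)

- all constants are for 20 °C and move with temperature by the activation energies and enthalpies

1. the flask with the highest amount of target, in percent of the starting material charged ("all alike" if they lie within 1.5 percentage points) (summer / noon / spring / dusk / all alike)
2. final target, as a percentage of the starting material charged, in summer
3. final target, as a percentage of the starting material charged, in noon
4. final target, as a percentage of the starting material charged, in spring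
5. final target, as a percentage of the starting material charged, in dusk

The enzyme is outnumbered 2000 to one, so the complexes hold hardly any of the starting material, and the unbound fraction is what I count as left.

I take summer, whose temperature is the one at which the constants are given. Complex A has two ways out: onward to target with constant 1300 h⁻¹, or back with constant 110 h⁻¹. The share going onward is therefore 0.922. Complex A lasts about 2.55 s, and because that is far shorter than the run, its level follows the free enzyme and the starting material from moment to moment, the usual quasi-steady state.

Starting material is then lost, per unit of itself, at a capture constant times the free enzyme. That capture constant is the rate constant of binding times the onward share, 59000 M⁻¹ h⁻¹. The route to spent catalyst adds far less than this, so I drop it.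

Complex B falls back with constant 6150 h⁻¹, which is faster than it goes on. Its onward share is 0.0610, and its capture constant is 48800 M⁻¹ h⁻¹.

Both fractional losses carry the same free enzyme, so it cancels in their ratio, however much of it unfolds or is spent. That ratio, 1.21, is the selectivity factor, the capture constant of starting material over that of second substrate. Integrated, it gives a rule for this temperature: the fraction of starting material left equals the fraction of second substrate left, raised to the power of the selectivity factor.

My reckoning stops there. The rule ties the two fractions together but carries no clock, so I commit to no yield for any flask. I commit to this: in summer, a smaller fraction of the starting material than of the second substrate is left as the run goes on, because the factor exceeds one.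

The forecast, which treats “the enzyme as a quasi-steady-state catalyst with the two substrates competing”, names summer as the best flask. It gives 90.3% for summer (88% to 92.5%), 19% for dusk (18% to 20%), 1.64% for noon (1.5% to 1.8%) and 0.066% for spring (0.058% to 0.075%).

The simulation gives summer as the best flask, with 90.5% of target in summer, 19.0% in dusk, 1.64% in noon and 0.0655% in spring, each inside the forecast's range.

At the end of summer, 14% of the second substrate is left; raised to the selectivity factor, that gives 9.53% of starting material, and the reading is 9.5%. A neighbour of summer, charged with 80 mM of second substrate (4.00 equiv) and otherwise the same, keeps the temperature and so the factor. It ends with 59.6% of its second substrate left, so the rule gives 53.5% of starting material left and 46.5% turned to target. In that neighbour the run leaves 54% of the starting material and ends with 46.5% of target.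

All constants stand for no real mixture; the flask was simulated.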